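**Assumptions (one line each)**
- The target is drawn as the open hydroxy-ketone (myriaporone 4); in solution it equilibrates with its C3 hemiketal (myriaporone 3), and the final product is taken as that equilibrating material.
- Carbons are numbered along the chain: C1 = ethyl CH3, C3 and C7 = ketones, C15 = propenyl CH3, C6′/C8′ = hydroxymethyl carbons. Target configuration: 5S,6S,8R,9S,10R,11S,12S,13Z. TBS = tert-butyldimethylsilyl.
- 1,1-Diphenylsilinan-4-one is not assumed to be purchasable and is made in two steps from commercial diphenyldivinylsilane.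

**Retrosynthetic overview**
1. Myriaporone 4 ⇐ global desilylation ⇐ C9–OH-directed epoxidation of a (10Z)-allylic alcohol (oxirane is the last ring formed) ⇐ C3 ketal hydrolysis.
2. C8–C9: anti boron aldol of a C1–C8 ketone with (2Z,4S,5Z)-2,4-dimethylhepta-2,5-dienal, itself made from (R)-Roche ester by Wittig and Still–Gennari olefinations.
3. C5–C6 plus both CH2OH arms: a new L-proline-catalysed anti-aldol of 1,1-diphenylsilinan-4-one (a ring-locked 1,5-dihydroxypentan-3-one surrogate) with a β-ketal aldehyde, then Fleming–Tamao opening of the silacycle.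
4. Ring order: borasilinane → silinanone (temporary ring, made first); dioxolane (protecting ring); silacycle opened; oxirane closed last.

**Route**

Step 1
Reactants: 1 diphenyldivinylsilane
Product: 2 1-methoxy-4,4-diphenyl-1,4-borasilinane
Conditions: 9-BBN (2 equiv), THF, rt; BH3·SMe2 (1 equiv), rt→65 °C; MeOH
Reagents that add atoms: borane–dimethyl sulfide (B.CSC); methanol (CO)
Why: Anti-Markovnikov hydroboration of both vinylsilane arms with 9-BBN puts boron on the terminal carbons, and borane exchange redistributes to the six-membered cyclic borinane, trapped as the B–OMe ester (cyclic hydroboration/exchange).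

Step 2
Reactants: 2 1-methoxy-4,4-diphenyl-1,4-borasilinane
Product: 3 1,1-diphenylsilinan-4-one
Conditions: Cl2CHOMe, LiOCEt3, THF, 0 °C→rt; then H2O2, NaOH, 0 °C
Reagents that add atoms: dichloromethyl methyl ether (COC(Cl)Cl); hydrogen peroxide (OO)
Why: DCME carbonylation of a borinic ester: two B→C migrations onto the carbenoid carbon and oxidation give the ring ketone.

Step 3
Reactants: 4 ethyl 3-oxopentanoate
Product: 5 ethyl 2-(2-ethyl-1,3-dioxolan-2-yl)acetate
Conditions: ethylene glycol, p-TsOH (cat.), toluene, reflux, Dean–Stark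
Reagents that add atoms: ethylene glycol (OCCO)
Why: Acid-catalysed ketalisation of the ketone carbonyl with azeotropic water removal; the ester is untouched.

Step 4
Reactants: 5 ethyl 2-(2-ethyl-1,3-dioxolan-2-yl)acetate
Product: 6 2-(2-ethyl-1,3-dioxolan-2-yl)acetaldehyde
Conditions: DIBAL-H (1.05 equiv), CH2Cl2, −78 °C; Rochelle salt
Reagents that add atoms: none
Why: DIBAL half-reduction; the aluminium hemiacetal is stabilised at −78 °C by chelation to a ketal oxygen and collapses to the aldehyde on work-up.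

Step 5
Reactants: 3 1,1-diphenylsilinan-4-one (3 equiv, excess recovered); 6 2-(2-ethyl-1,3-dioxolan-2-yl)acetaldehyde
Product: 7 (3S)-3-[(1S)-2-(2-ethyl-1,3-dioxolan-2-yl)-1-hydroxyethyl]-1,1-diphenylsilinan-4-one
Conditions: L-proline (30 mol%), DMSO, H2O (3 equiv), rt, 48–72 h
Reagents that add atoms: none
Why: Proposed new method: L-proline-catalysed direct aldol of a 4-silacyclohexanone used as a ring-locked equivalent of 1,5-dihydroxypentan-3-one. The ketone forms the necessarily (E)-endocyclic enamine, and the proline carboxylic acid delivers the aldehyde Re face through the chair-like hydrogen-bonded (Houk–List) transition state with the aldehyde substituent equatorial, giving the anti adduct, forming C5–C6 and setting C5 (S) and C6 (S) in the same absolute sense as the cyclohexanone/L-proline anti-aldol. The ring is needed because the acyclic ketone is too unreactive in enamine catalysis, and the β-quaternary, inductively activated aldehyde resists self-aldol. Closest known reaction type: proline-catalysed anti-aldol of cyclohexanone and of tetrahydrothiopyran-4-one (a sulfur-bridged pentan-3-one surrogate).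

Step 6
Reactants: 7
Product: 8 (3S)-3-[(1S)-1-[(tert-butyldimethylsilyl)oxy]-2-(2-ethyl-1,3-dioxolan-2-yl)ethyl]-1,1-diphenylsilinan-4-one
Conditions: TBSOTf (1.2 equiv), 2,6-lutidine, CH2Cl2, −78 °C
Reagents that add atoms: TBSOTf (CC(C)(C)[Si](C)(C)OS(=O)(=O)C(F)(F)F)
Why: O-silylation of the secondary aldol hydroxyl at low temperature blocks retro-aldol; the ketone dioxolane tolerates silyl triflate/lutidine at −78 °C.

Step 7
Reactants: 8
Product: 9 (4S,5S)-5-[(tert-butyldimethylsilyl)oxy]-6-(2-ethyl-1,3-dioxolan-2-yl)-1-hydroxy-4-(hydroxymethyl)hexan-3-one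
Conditions: ICl (1.2 equiv), CH2Cl2, 0 °C; then KF, KHCO3, 30% H2O2, THF/MeOH, rt→40 °C
Reagents that add atoms: hydrogen peroxide (OO)
Why: Fleming–Tamao oxidation: neutral ipso-iododesilylation of one phenyl gives a chlorosilane, and fluoride/peroxide then oxidises both ring Si–CH2 bonds with retention, opening the silacycle to the C6′ and C8′ primary alcohols without touching C5/C6; no peracid is used, so Baeyer–Villiger is avoided.

Step 8
Reactants: 9
Product: 10 (4S,5S)-1,5-bis[(tert-butyldimethylsilyl)oxy]-4-{[(tert-butyldimethylsilyl)oxy]methyl}-6-(2-ethyl-1,3-dioxolan-2-yl)hexan-3-one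
Conditions: TBSCl (2.5 equiv), imidazole, DMF, 0 °C→rt
Reagents that add atoms: TBSCl (CC(C)(C)[Si](C)(C)Cl)
Why: Standard silylation of the two primary alcohols under mild base that does not enolise or eliminate the β-silyloxy ketone.

Step 9
Reactants: 11 methyl (R)-3-hydroxy-2-methylpropanoate ((R)-Roche ester)
Product: 12 methyl (R)-3-[(tert-butyldimethylsilyl)oxy]-2-methylpropanoate
Conditions: TBSCl, imidazole, CH2Cl2, rt
Reagents that add atoms: TBSCl (CC(C)(C)[Si](C)(C)Cl)
Why: Primary alcohol silylation; the Roche stereocentre becomes C12 (the ester carbon becomes C13, the CH2O carbon becomes C11).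

Step 10
Reactants: 12
Product: 13 (R)-3-[(tert-butyldimethylsilyl)oxy]-2-methylpropanal
Conditions: DIBAL-H (1.05 equiv), CH2Cl2, −78 °C
Reagents that add atoms: none
Why: Low-temperature DIBAL half-reduction to the aldehyde, which is used at once to avoid α-epimerisation.

Step 11
Reactants: 13
Product: 14 tert-butyldimethyl{[(2S,3Z)-2-methylpent-3-en-1-yl]oxy}silane
Conditions: EtPPh3Br, NaHMDS, THF, −78 °C→rt
Reagents that add atoms: ethyltriphenylphosphonium bromide (CC[P+](c1ccccc1)(c1ccccc1)c1ccccc1.[Br-])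
Why: Salt-free Wittig reaction of a non-stabilised ylide gives the (Z)-propenyl unit (C13=C14) under kinetic control; the descriptor changes R→S only through CIP priorities.

Step 12
Reactants: 14
Product: 15 (2S,3Z)-2-methylpent-3-en-1-ol
Conditions: TBAF, THF, 0 °C→rt (volatile; concentrate cold)
Reagents that add atoms: none
Why: Fluoride desilylation; no other functionality is present.

Step 13
Reactants: 15
Product: 16 (2S,3Z)-2-methylpent-3-enal
Conditions: Dess–Martin periodinane, NaHCO3, CH2Cl2, 0 °C; solution used directly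
Reagents that add atoms: none
Why: Buffered, amine-free Dess–Martin oxidation minimises epimerisation and conjugation of the β,γ-unsaturated α-methyl aldehyde.

Step 14
Reactants: 16
Product: 17 ethyl (2Z,4S,5Z)-2,4-dimethylhepta-2,5-dienoate
Conditions: (CF3CH2O)2P(O)CH(CH3)CO2Et, KHMDS, 18-crown-6, THF, −78 °C
Reagents that add atoms: ethyl 2-[bis(2,2,2-trifluoroethoxy)phosphoryl]propanoate (CCOC(=O)C(C)P(=O)(OCC(F)(F)F)OCC(F)(F)F)
Why: Still–Gennari olefination gives the (Z)-trisubstituted enoate (ester carbon cis to C12), the geometry later needed for the cis C9/C12 epoxide; the weakly basic phosphonate anion at −78 °C spares the α-stereocentre.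

Step 15
Reactants: 17
Product: 18 (2Z,4S,5Z)-2,4-dimethylhepta-2,5-dien-1-ol
Conditions: DIBAL-H (2.2 equiv), CH2Cl2, −78 °C
Reagents that add atoms: none
Why: 1,2-Reduction of the enoate to the allylic alcohol without touching either Z-alkene.

Step 16
Reactants: 18
Product: 19 (2Z,4S,5Z)-2,4-dimethylhepta-2,5-dienal
Conditions: Dess–Martin periodinane, NaHCO3, CH2Cl2, 0 °C; used immediately
Reagents that add atoms: none
Why: Neutral oxidation of the allylic alcohol keeps the (Z)-enal geometry.

Step 17
Reactants: 10; 19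
Product: 20 (2S,3S,5R,6S,7Z,9S,10Z)-2-[(tert-butyldimethylsilyl)oxy]-3,5-bis{[(tert-butyldimethylsilyl)oxy]methyl}-1-(2-ethyl-1,3-dioxolan-2-yl)-6-hydroxy-7,9-dimethyldodeca-7,10-dien-4-one
Conditions: (c-Hex)2BCl, Et3N, Et2O, −78→0 °C; then 19, −78→−20 °C; MeOH, pH 7 buffer, H2O2, 0 °C
Reagents that add atoms: none
Why: Paterson-type boron aldol: Cy2BCl/Et3N enolises only the unhindered C8 methylene to the (E)-enol borinate, and the chair Zimmerman–Traxler transition state gives the 8,9-anti adduct. Facial control comes from C6: its H eclipses the enolate, the smaller CH2OTBS arm sits over the transition state and the bulkier CH(OTBS)R arm points away (the anti,anti sense of α′-alkoxymethyl ketones), giving C8 (R) and C9 (S).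

Step 18
Reactants: 20
Product: 21 (5S,6S,8R,9S,10Z,12S,13Z)-5-[(tert-butyldimethylsilyl)oxy]-6,8-bis{[(tert-butyldimethylsilyl)oxy]methyl}-9-hydroxy-10,12-dimethylpentadeca-10,13-diene-3,7-dione
Conditions: PPTS (cat.), acetone/H2O (10:1), 45 °C
Reagents that add atoms: water (O)
Why: Mild acid-catalysed ketal hydrolysis/transketalisation unmasks the C3 ketone while TBS ethers, the allylic alcohol and both Z-alkenes survive.

Step 19
Reactants: 21
Product: 22 (5S,6S,8R,9S)-5-[(tert-butyldimethylsilyl)oxy]-6,8-bis{[(tert-butyldimethylsilyl)oxy]methyl}-9-hydroxy-9-{(2R,3S)-2-methyl-3-[(2S,3Z)-pent-3-en-2-yl]oxiran-2-yl}nonane-3,7-dione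
Conditions: mCPBA (1.1 equiv), NaHCO3, CH2Cl2, −20 °C
Reagents that add atoms: mCPBA (OOC(=O)c1cccc(Cl)c1)
Why: Hydroxyl-directed (Henbest) epoxidation: the free C9–OH hydrogen-bonds the peracid and, with the C9–H eclipsing the (Z)-olefin to minimise A(1,3) strain, delivers oxygen to the threo face, setting C10 (R) and C11 (S). The directed, trisubstituted alkene reacts well ahead of the remote Z-disubstituted C13=C14.

Step 20
Reactants: 22
Product: 23 myriaporone 4, (5S,6S,8R,9S)-5,9-dihydroxy-6,8-bis(hydroxymethyl)-9-{(2R,3S)-2-methyl-3-[(2S,3Z)-pent-3-en-2-yl]oxiran-2-yl}nonane-3,7-dione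
Conditions: HF·pyridine, excess pyridine, THF, 0 °C→rt
Reagents that add atoms: none
Why: Buffered fluoride desilylation removes all three TBS groups without acid or base strong enough to open the epoxide or trigger retro-aldol or elimination.

**Compound list**
1 | diphenyldivinylsilane | C=C[Si](C=C)(c1ccccc1)c1ccccc1 | starting material
2 | 1-methoxy-4,4-diphenyl-1,4-borasilinane | COB1CC[Si](CC1)(c1ccccc1)c1ccccc1 | intermediate
3 | 1,1-diphenylsilinan-4-one | O=C1CC[Si](CC1)(c1ccccc1)c1ccccc1 | intermediate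
4 | ethyl 3-oxopentanoate | CCC(=O)CC(=O)OCC | starting material
5 | ethyl 2-(2-ethyl-1,3-dioxolan-2-yl)acetate | CCOC(=O)CC1(CC)OCCO1 | intermediate
6 | 2-(2-ethyl-1,3-dioxolan-2-yl)acetaldehyde | CCC1(CC=O)OCCO1 | intermediate
7 | (3S)-3-[(1S)-2-(2-ethyl-1,3-dioxolan-2-yl)-1-hydroxyethyl]-1,1-diphenylsilinan-4-one | O=C1CC[Si](c2ccccc2)(c3ccccc3)C[C@H]1[C@@H](O)CC4(CC)OCCO4 | intermediate
8 | (3S)-3-[(1S)-1-(TBS-oxy)-2-(2-ethyl-1,3-dioxolan-2-yl)ethyl]-1,1-diphenylsilinan-4-one | O=C1CC[Si](c2ccccc2)(c3ccccc3)C[C@H]1[C@@H](O[Si](C)(C)C(C)(C)C)CC4(CC)OCCO4 | intermediate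
9 | (4S,5S)-5-(TBS-oxy)-6-(2-ethyl-1,3-dioxolan-2-yl)-1-hydroxy-4-(hydroxymethyl)hexan-3-one | OCCC(=O)[C@@H](CO)[C@@H](O[Si](C)(C)C(C)(C)C)CC1(CC)OCCO1 | intermediate
10 | (4S,5S)-1,5-bis(TBS-oxy)-4-[(TBS-oxy)methyl]-6-(2-ethyl-1,3-dioxolan-2-yl)hexan-3-one | CC(C)(C)[Si](C)(C)OCCC(=O)[C@@H](CO[Si](C)(C)C(C)(C)C)[C@@H](O[Si](C)(C)C(C)(C)C)CC1(CC)OCCO1 | intermediate
11 | methyl (R)-3-hydroxy-2-methylpropanoate | COC(=O)[C@H](C)CO | starting material
12 | methyl (R)-3-(TBS-oxy)-2-methylpropanoate | COC(=O)[C@H](C)CO[Si](C)(C)C(C)(C)C | intermediate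
13 | (R)-3-(TBS-oxy)-2-methylpropanal | O=C[C@H](C)CO[Si](C)(C)C(C)(C)C | intermediate
14 | tert-butyldimethyl{[(2S,3Z)-2-methylpent-3-en-1-yl]oxy}silane | C/C=C\[C@H](C)CO[Si](C)(C)C(C)(C)C | intermediate
15 | (2S,3Z)-2-methylpent-3-en-1-ol | C/C=C\[C@H](C)CO | intermediate
16 | (2S,3Z)-2-methylpent-3-enal | C/C=C\[C@H](C)C=O | intermediate
17 | ethyl (2Z,4S,5Z)-2,4-dimethylhepta-2,5-dienoate | C/C=C\[C@H](C)/C=C(/C)C(=O)OCC | intermediate
18 | (2Z,4S,5Z)-2,4-dimethylhepta-2,5-dien-1-ol | C/C=C\[C@H](C)/C=C(/C)CO | intermediate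
19 | (2Z,4S,5Z)-2,4-dimethylhepta-2,5-dienal | C/C=C\[C@H](C)/C=C(/C)C=O | intermediate
20 | (2S,3S,5R,6S,7Z,9S,10Z)-2-(TBS-oxy)-3,5-bis[(TBS-oxy)methyl]-1-(2-ethyl-1,3-dioxolan-2-yl)-6-hydroxy-7,9-dimethyldodeca-7,10-dien-4-one | C/C=C\[C@H](C)/C=C(/C)[C@@H](O)[C@@H](CO[Si](C)(C)C(C)(C)C)C(=O)[C@@H](CO[Si](C)(C)C(C)(C)C)[C@@H](O[Si](C)(C)C(C)(C)C)CC1(CC)OCCO1 | intermediate
21 | (5S,6S,8R,9S,10Z,12S,13Z)-5-(TBS-oxy)-6,8-bis[(TBS-oxy)methyl]-9-hydroxy-10,12-dimethylpentadeca-10,13-diene-3,7-dione | C/C=C\[C@H](C)/C=C(/C)[C@@H](O)[C@@H](CO[Si](C)(C)C(C)(C)C)C(=O)[C@@H](CO[Si](C)(C)C(C)(C)C)[C@@H](O[Si](C)(C)C(C)(C)C)CC(=O)CC | intermediate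
22 | (5S,6S,8R,9S)-5-(TBS-oxy)-6,8-bis[(TBS-oxy)methyl]-9-hydroxy-9-{(2R,3S)-2-methyl-3-[(2S,3Z)-pent-3-en-2-yl]oxiran-2-yl}nonane-3,7-dione | C/C=C\[C@H](C)[C@@H]1O[C@]1(C)[C@@H](O)[C@@H](CO[Si](C)(C)C(C)(C)C)C(=O)[C@@H](CO[Si](C)(C)C(C)(C)C)[C@@H](O[Si](C)(C)C(C)(C)C)CC(=O)CC | intermediate
23 | myriaporone 4 | C/C=C\[C@H](C)[C@@H]1O[C@]1(C)[C@@H](O)[C@@H](CO)C(=O)[C@@H](CO)[C@@H](O)CC(=O)CC | target

**Totals**
- Total step count: 20
- Longest linear sequence: 12 steps (11 → 19 in Steps 9–16, then Steps 17–20)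

**Three steps most likely to fail**
1. Step 5 (proposed new silinanone proline aldol). Risks: low enamine reactivity or eroded dr/ee with the flattened silacycle, and aldehyde self-condensation. Fallback (known chemistry): set C5/C6 by Ir-catalysed anti-(hydroxymethyl)allylation of 2-(2-ethyl-1,3-dioxolan-2-yl)ethanol (LiAlH4 reduction of 5) with vinyl ethylene carbonate. Then bis-TBS protection, ozonolysis to the C7 aldehyde, vinylMgBr addition and Dess–Martin oxidation to the vinyl ketone, Cu-catalysed B2pin2 conjugate borylation with NaBO3 oxidation, and TBS protection converge on ketone 10.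
2. Step 7 (double Fleming–Tamao ring opening next to a ketone). Risks: sluggish phenyl cleavage, α-iodination, or retro-aldol/elimination under the basic peroxide. Fallback: redesign the linchpin as 1,1-bis(4-methoxyphenyl)silinan-4-one (from dichlorodivinylsilane and 4-MeOC6H4MgBr, then Steps 1–2), whose electron-rich aryl groups undergo ipso-cleavage at −78 °C, so the oxidation can be run on a pre-formed fluorosilane under milder conditions.
3. Step 17 (facial selectivity of the second aldol from the C6 stereocentre, and integrity of the Z-enal). Fallback: change the control element from sterics to ether direction by capping the C6′/C8′ alcohols of 9 as PMB ethers (PMB trichloroacetimidate), so the α′-CH2OPMB group enforces the established anti,anti induction. The PMB groups are removed with DDQ after ketal hydrolysis, and the epoxidation and final HF step are then run on the C5-mono-TBS triol.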